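**Retrosynthetic overview**
1. Target ⇒ isomeric labdane-type 8β,9β-epoxide. An acid-triggered relay of 1,2-shifts (CH3 C10→C9, H C5→C10, CH3 C4→C5, loss of H-3) turns the 4,4,10-trimethyldecalin into the 4,5,9-trimethyl clerodane and frees the 8β-OH.
2. Epoxide ⇒ 6-oxo triene lactone by C7 enolate hydroxylation, C6 reduction, OH-directed epoxidation and two acylations. All oxidations are finished before the Δ3 alkene exists.
3. Triene lactone ⇒ C11 aldehyde + butenolide phosphonate (Horner–Wadsworth–Emmons, C11=C12).
4. Ring B ⇒ enantioselective [4+2] of a ring-A 2-ethoxydiene with but-2-ynal (bonds C7–C8 and C9–C10; sets C10).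
5. Ring order: ring A (from 2-methylcyclohexanone) and the butenolide are bought as rings. Ring B is the only carbocycle formed. The last step forms no ring.

Convention: the decalin is C1–C10 and the chain on C9 is C11–C16, in labdane/clerodane numbering. α (below) and β (above) describe the faces as actually drawn, with ring A on the left and C10 at the top of the ring fusion.
Assumption: but-2-ynal and 4-(bromomethyl)furan-2(5H)-one are taken as purchasable, and the catalyst antipode named in step 4 is taken to give the 10R adduct (otherwise its mirror image is used).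

**Step 1**
Reactants: 1 2-methylcyclohexanone (racemic)
Product: 3 2,2,6-trimethylcyclohexanone (racemic), via 2,6-dimethylcyclohexanone 2 (not isolated)
Conditions: LiN(iPr)2 (1.05 equiv), THF, −78 °C; MeI (1.1 equiv), to 0 °C; recool, LiN(iPr)2 (1.1 equiv); MeI (1.3 equiv), −78 °C to rt, one flask
Reagents that add atoms: iodomethane CI
Why: Two successive enolate alkylations; whichever dimethyl isomer forms first, the second methylation converges on the same 2,2,6-trimethyl ketone, and its single stereocentre is erased in step 2.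

**Step 2**
Reactants: 3 2,2,6-trimethylcyclohexanone
Product: 4 2,6,6-trimethylcyclohex-1-en-1-yl trifluoromethanesulfonate
Conditions: LiN(iPr)2, THF, −78 to 0 °C; PhNTf2, 0 °C to rt
Reagents that add atoms: N-phenylbis(trifluoromethanesulfonimide) O=S(=O)(N(c1ccccc1)S(=O)(=O)C(F)(F)F)C(F)(F)F
Why: The ketone has a single α-hydrogen, so enolate O-sulfonylation (enol triflate formation) gives one tetrasubstituted enol triflate and no stereocentre.

**Step 3**
Reactants: 4 2,6,6-trimethylcyclohex-1-en-1-yl trifluoromethanesulfonate; 5 ethyl vinyl ether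
Product: 8 2-(1-ethoxyvinyl)-1,3,3-trimethylcyclohex-1-ene, via 1-ethoxyvinyllithium 6 (not isolated), via (1-ethoxyvinyl)zinc chloride 7 (not isolated)
Conditions: 5, t-BuLi, THF, −78 to 0 °C; ZnCl2, 0 °C; then 4, Pd(PPh3)4 (5 mol %), THF, 50 °C
Reagents that add atoms: none
Why: Negishi cross-coupling of an α-alkoxyvinylzinc reagent with the hindered enol triflate under zerovalent palladium forms the C5–C6 bond and delivers the 2-ethoxydiene directly; no stereocentre.

**Step 4**
Reactants: 8 2-(1-ethoxyvinyl)-1,3,3-trimethylcyclohex-1-ene; 9 but-2-ynal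
Product: 10 (10R)-6-ethoxydrima-5,8-dien-11-al (angular CH3 α)
Conditions: (S)-3,3-diphenyl-1-(2-methylphenyl)tetrahydro-1H,3H-pyrrolo[1,2-c][1,3,2]oxazaborole protonated by HNTf2 (20 mol %), CH2Cl2, −78 to −40 °C
Reagents that add atoms: none
Why: Catalytic enantioselective, strongly asynchronous Diels–Alder reaction of a 2-alkoxydiene with an alkynal; the nucleophilic CH2 terminus (C7) attacks the β-carbon of the ynal ("para" rule), so CHO ends on C9 next to the new quaternary C10, whose 10R configuration is fixed by the chiral oxazaborolidinium ion shielding one face of the bound aldehyde.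

**Step 5**
Reactants: 11 4-(bromomethyl)furan-2(5H)-one
Product: 12 diethyl [(5-oxo-2,5-dihydrofuran-3-yl)methyl]phosphonate
Conditions: P(OEt)3 (1.2 equiv), toluene, 110 °C
Reagents that add atoms: triethyl phosphite CCOP(OCC)OCC
Why: Michaelis–Arbuzov reaction of a reactive allylic bromide; no stereocentre.

**Step 6**
Reactants: 10 (10R)-6-ethoxydrima-5,8-dien-11-al; 12 diethyl [(5-oxo-2,5-dihydrofuran-3-yl)methyl]phosphonate
Product: 14 6-oxolabda-8,11E,13-trien-15,16-olide (5β-H/10α-CH3 trans-decalin), via ethoxy tetraene lactone 13 (not isolated)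
Conditions: 12, LiN(SiMe3)2, THF, −78 °C; 10, −78 to 0 °C; then 1 M HCl, THF, rt, 2 h
Reagents that add atoms: water O
Why: Horner–Wadsworth–Emmons olefination with a vinylogous stabilised phosphonate (the cyclic analogue of the 4-phosphonocrotonates that olefinate β-cyclocitral) gives the 11E alkene, and acid hydrolysis of the enol ether with equilibration through the enol sets the more stable trans fusion (5β-H anti to 10α-CH3).

**Step 7**
Reactants: 14 6-oxolabda-8,11E,13-trien-15,16-olide
Product: 15 7β-hydroxy-6-oxolabda-8,11E,13-trien-15,16-olide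
Conditions: KN(SiMe3)2 (1.0 equiv), THF, −78 °C; 3-phenyl-2-(phenylsulfonyl)oxaziridine, −78 °C; AcOH quench at −78 °C
Reagents that add atoms: 3-phenyl-2-(phenylsulfonyl)oxaziridine O=S(=O)(c1ccccc1)N1OC1c1ccccc1
Why: Davis enolate oxidation; the doubly activated C7–H is removed first, the extended enolate reacts α to the ketone as Hagemann-ester-type anions do, and the reagent comes from the β face because the α face carries the axial 10α- and 4α-methyl groups, giving the axial 7β-OH.

**Step 8**
Reactants: 15 7β-hydroxy-6-oxolabda-8,11E,13-trien-15,16-olide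
Product: 16 6α,7β-dihydroxylabda-8,11E,13-trien-15,16-olide
Conditions: NaBH4, CeCl3·7H2O, MeOH/THF, −78 to −40 °C
Reagents that add atoms: none
Why: Luche reduction; hydride can reach C6 only from the β face because the α face is closed by the two syn-axial methyl groups, giving the axial 6α-alcohol (trans-diaxial diol) while the lactone is untouched.

**Step 9**
Reactants: 16 6α,7β-dihydroxylabda-8,11E,13-trien-15,16-olide
Product: 17 8β,9β-epoxy-6α,7β-dihydroxylabda-11E,13-dien-15,16-olide
Conditions: VO(acac)2 (5 mol %), t-BuOOH (1.2 equiv, decane), CH2Cl2, 0 °C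
Reagents that add atoms: tert-butyl hydroperoxide CC(C)(C)OO
Why: Hydroxyl-directed vanadium-catalysed epoxidation; the pseudo-axial allylic 7β-OH delivers oxygen only to the β face of C8=C9, leaving C11=C12 and C13=C14 untouched and setting C8 and C9.

**Step 10**
Reactants: 17 8β,9β-epoxy-6α,7β-dihydroxylabda-11E,13-dien-15,16-olide
Product: 19 6α-acetoxy-8β,9β-epoxy-7β-isobutyryloxylabda-11E,13-dien-15,16-olide, via 7-isobutyrate 18 (not isolated)
Conditions: i-PrCOCl (1.1 equiv), Et3N, 4-dimethylaminopyridine (0.1 equiv), CH2Cl2, −20 to 0 °C; then Ac2O (5 equiv), 4-dimethylaminopyridine (1 equiv), 40 °C; Et3N-deactivated silica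
Reagents that add atoms: isobutyryl chloride CC(C)C(=O)Cl; acetic anhydride CC(=O)OC(C)=O
Why: Sequential nucleophile-catalysed acylations in one flask; the 7β-OH reacts first because the 6α-OH is syn-axial to two methyl groups and needs excess anhydride and warming, the trans-diaxial arrangement excludes acyl migration, and no stereocentre changes.

**Step 11**
Reactants: 19 6α-acetoxy-8β,9β-epoxy-7β-isobutyryloxylabda-11E,13-dien-15,16-olide
Product: 20 6α-acetoxy-8β-hydroxy-7β-isobutyryloxycleroda-3,11E,13-trien-15,16-olide (CNP0207114.1)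
Conditions: HNTf2 (2 mol %), (CF3)2CHOH/CH2Cl2 1:3, −40 °C, 30 min; Et3N quench
Reagents that add atoms: none
Why: Proposed new method: protonation of the tetrasubstituted epoxide in the non-nucleophilic, cation-stabilising (CF3)2CHOH medium breaks the C9–O bond (tertiary and allylic, whereas C8 is deactivated by the neighbouring C7 ester), and the only σ bond antiperiplanar to it, the axial C10–CH3 (α), migrates to C9; the all-trans-diaxial array 5β-H, 4α-CH3, 3β-H then relays the charge (H C5→C10, CH3 C4→C5) to C4, the tertiary position farthest from the three electron-withdrawing oxygens of ring B, helped by release of the 4α-CH3/10α-CH3/6α-OAc syn-axial strain, and loss of H-3 gives the Δ3 alkene and returns the proton; every shift is suprafacial with inversion at the receiving carbon, so 9α-CH3/9β-side chain, 10β-H and 5α-CH3 follow from the 8β,9β-epoxide and the 10α-CH3/5β-H fusion, the 8β-OH is freed and the diaxial 6,7-diester becomes diequatorial; the closest known reaction types are the Westphalen–Lettré rearrangement (where an antiperiplanar vicinal acetate likewise does not intercept the cation), the Lewis-acid backbone rearrangements of steroid and triterpene epoxides and the epoxide-triggered eudesmane-to-eremophilane methyl shift, none of which has been carried through four events on an ester- and dienyl-lactone-bearing labdane epoxide.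

**Compound list**
1 | 2-methylcyclohexanone (racemic) | CC1CCCCC1=O | starting material
2 | 2,6-dimethylcyclohexanone (cis/trans mixture) | CC1CCCC(C)C1=O | intermediate
3 | 2,2,6-trimethylcyclohexanone (racemic) | CC1CCCC(C)(C)C1=O | intermediate
4 | 2,6,6-trimethylcyclohex-1-en-1-yl trifluoromethanesulfonate | CC1=C(OS(=O)(=O)C(F)(F)F)C(C)(C)CCC1 | intermediate
5 | ethyl vinyl ether | C=COCC | starting material
6 | 1-ethoxyvinyllithium | [Li]C(=C)OCC | intermediate
7 | (1-ethoxyvinyl)zinc chloride | Cl[Zn]C(=C)OCC | intermediate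
8 | 2-(1-ethoxyvinyl)-1,3,3-trimethylcyclohex-1-ene | C=C(OCC)C1=C(C)CCCC1(C)C | intermediate
9 | but-2-ynal | CC#CC=O | starting material
10 | (10R)-6-ethoxydrima-5,8-dien-11-al: 4,4,10-trimethyl decalin with C5=C6 and C8=C9, OEt on C6, CH3 on C8, CHO on C9, angular CH3 α | CCOC1=C2C(C)(C)CCC[C@@]2(C)C(C=O)=C(C)C1 | intermediate
11 | 4-(bromomethyl)furan-2(5H)-one | O=C1C=C(CBr)CO1 | starting material
12 | diethyl [(5-oxo-2,5-dihydrofuran-3-yl)methyl]phosphonate | CCOP(=O)(CC1=CC(=O)OC1)OCC | intermediate
13 | 6-ethoxylabda-5,8,11E,13-tetraen-15,16-olide (10α-CH3) | CCOC1=C2C(C)(C)CCC[C@@]2(C)C(/C=C/C3=CC(=O)OC3)=C(C)C1 | intermediate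
14 | 6-oxolabda-8,11E,13-trien-15,16-olide (5β-H, 10α-CH3) | O=C1CC(C)=C(/C=C/C3=CC(=O)OC3)[C@]2(C)CCCC(C)(C)[C@@H]12 | intermediate
15 | 7β-hydroxy-6-oxolabda-8,11E,13-trien-15,16-olide (5β-H, 10α-CH3) | O=C1[C@H](O)C(C)=C(/C=C/C3=CC(=O)OC3)[C@]2(C)CCCC(C)(C)[C@@H]12 | intermediate
16 | 6α,7β-dihydroxylabda-8,11E,13-trien-15,16-olide (trans-diaxial diol) | O[C@H]1[C@H](O)C(C)=C(/C=C/C3=CC(=O)OC3)[C@]2(C)CCCC(C)(C)[C@@H]12 | intermediate
17 | 8β,9β-epoxy-6α,7β-dihydroxylabda-11E,13-dien-15,16-olide | O[C@H]1[C@H](O)[C@]2(C)O[C@]2(/C=C/C3=CC(=O)OC3)[C@]4(C)CCCC(C)(C)[C@@H]14 | intermediate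
18 | 8β,9β-epoxy-6α-hydroxy-7β-isobutyryloxylabda-11E,13-dien-15,16-olide | O[C@H]1[C@H](OC(=O)C(C)C)[C@]2(C)O[C@]2(/C=C/C3=CC(=O)OC3)[C@]4(C)CCCC(C)(C)[C@@H]14 | intermediate
19 | 6α-acetoxy-8β,9β-epoxy-7β-isobutyryloxylabda-11E,13-dien-15,16-olide | CC(=O)O[C@H]1[C@H](OC(=O)C(C)C)[C@]2(C)O[C@]2(/C=C/C3=CC(=O)OC3)[C@]4(C)CCCC(C)(C)[C@@H]14 | intermediate
20 | 6α-acetoxy-8β-hydroxy-7β-isobutyryloxycleroda-3,11E,13-trien-15,16-olide (5α-CH3, 8α-CH3, 9α-CH3, 10β-H) | CC(=O)O[C@H]1[C@H](OC(=O)C(C)C)[C@](C)(O)[C@](C)(/C=C/C2=CC(=O)OC2)[C@H]2CCC=C(C)[C@]12C | target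

**Step count and risks**
Total step count: 11, of which step 5 lies on the side branch. Longest linear sequence: 10 (steps 1–4 and 6–11).

**Step 11 (the proposed new step).**
- How it may fail: the relay may stall after the first methyl shift by loss of H-5 or H-1. It may also divert to an 8-ketone by a shift from C8, or end in the exocyclic alkene.
- Fallback: sets out from 19 and comes back at 20, using known reaction types only.
- BF3·OEt2 in CH2Cl2 at −78 °C is the classical Westphalen-type regime, in which only the angular methyl moves and the C10 cation loses H-5. It gives 6α-acetoxy-8β-hydroxy-7β-isobutyryloxyhalima-5(10),11E,13-trien-15,16-olide F1.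
- The remaining shift is then triggered separately and irreversibly with N-bromosuccinimide (1.0 equiv) in (CF3)2CHOH/CH2Cl2. This is a bromonium-induced Wagner–Meerwein shift: a β-bromonium ion forms on the tetrasubstituted alkene, the 4α-methyl moves to C5, and H-3 is lost. The product is 6α-acetoxy-10β-bromo-8β-hydroxy-7β-isobutyryloxycleroda-3,11E,13-trien-15,16-olide F2.
- Radical dehalogenation with (Me3Si)3SiH/Et3B/air gives 20. Hydrogen is delivered to the C10 radical from the β face, because the α face carries the methyl groups on C5 and C9.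

**Step 4.**
- How it may fail: the diene is twisted and carries an inside methyl group at its reacting terminus, so rate and enantioselectivity under the chiral catalyst are uncertain.
- Fallback: sets out from 8 and 9 and comes back at 10, replacing asymmetric catalysis by resolution.
- The cycloaddition is run with achiral Me2AlCl (CH2Cl2, −78 to 0 °C), or thermally in a sealed tube. This gives the racemate, that is 10 together with its mirror image (10S)-6-ethoxydrima-5,8-dien-11-al F3.
- The two are separated by preparative chromatography on amylose tris(3,5-dimethylphenylcarbamate) with hexane/i-PrOH/0.1 % Et3N.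

**Step 7.**
- How it may fail: the long delocalised enolate may be oxidised at a remote carbon. The α-ketol may also isomerise under base to the conjugated 7-oxo-6-ol.
- Fallback: sets out from 14 and comes back at 15, replacing the free enolate by a Rubottom oxidation.
- Soft enolisation with t-BuMe2SiOSO2CF3/Et3N gives 6-(tert-butyldimethylsilyloxy)labda-6,8,11E,13-tetraen-15,16-olide F4.
- Dimethyldioxirane (acetone, −40 °C) epoxidises its most electron-rich alkene, C6=C7, from the β face. Silyl migration then gives 7β-(tert-butyldimethylsilyloxy)-6-oxolabda-8,11E,13-trien-15,16-olide F5.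
- HF·pyridine in THF at 0 °C gives 15 under non-basic conditions.

**Further compounds**
F1 | step 11 | 6α-acetoxy-8β-hydroxy-7β-isobutyryloxyhalima-5(10),11E,13-trien-15,16-olide | CC(=O)O[C@H]1[C@H](OC(=O)C(C)C)[C@](C)(O)[C@](C)(/C=C/C2=CC(=O)OC2)C3=C1C(C)(C)CCC3
F2 | step 11 | 6α-acetoxy-10β-bromo-8β-hydroxy-7β-isobutyryloxycleroda-3,11E,13-trien-15,16-olide | CC(=O)O[C@H]1[C@H](OC(=O)C(C)C)[C@](C)(O)[C@](C)(/C=C/C2=CC(=O)OC2)[C@@]2(Br)CCC=C(C)[C@]12C
F3 | step 4 | (10S)-6-ethoxydrima-5,8-dien-11-al | CCOC1=C2C(C)(C)CCC[C@]2(C)C(C=O)=C(C)C1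
F4 | step 7 | 6-(tert-butyldimethylsilyloxy)labda-6,8,11E,13-tetraen-15,16-olide | CC(C)(C)[Si](C)(C)OC1=CC(C)=C(/C=C/C3=CC(=O)OC3)[C@]2(C)CCCC(C)(C)[C@@H]12
F5 | step 7 | 7β-(tert-butyldimethylsilyloxy)-6-oxolabda-8,11E,13-trien-15,16-olide | O=C1[C@H](O[Si](C)(C)C(C)(C)C)C(C)=C(/C=C/C3=CC(=O)OC3)[C@]2(C)CCCC(C)(C)[C@@H]12
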